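## Retrosynthetic overview

1. Target 34 ⇐ bis(methyl ether) 33 (oxidative demethylation) ⇐ β-keto sulfone 31 ⇐ δ-lactone 19 + allylic sulfone 28; both β,γ-unsaturated ketones appear only in the last three steps.
2. Lactone 19 ⇐ aldehyde acid 15 + prenylbarium chloride; 15 ⇐ ozonolysis of silyl enol ether 13 ⇐ meso ketone 11 by enantiotopos-selective deprotonation, which fixes the absolute configuration.
3. Ketone 11 ⇐ C2v dione 7 (mono-ketal, Wolff–Kishner) ⇐ Weiss–Cook condensation of butane-2,3-dione with two molecules of dimethyl 3-oxopentanedioate.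
4. Enabling feature: the two adjacent methyl-bearing quaternary ring carbons are bridged twice by three carbons, once by the ring CH2–CH2–CH2 and once, latently, by the acyl carbon on one of them together with the CH2–C(=O) on the other. Joining those two side-chain roots gives cis-1,5-dimethylbicyclo[3.3.0]octane-3,7-dione, whose cis ring fusion is the cis-dimethyl relation of the target.
5. Ring order: the cyclopentane of the target and the sacrificial ring B are formed together in step 1; ring B is cut in step 6; a temporary δ-lactone is closed in step 7 and opened in step 13; the quinone ring is bought as an arene.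

Key step: step 1

Assumption 1: which of the two enantiotopic CH2 groups of 11 each enantiomer of the amide attacks is not assigned in advance; the enantiomer that favours the enol ether drawn is used.

Assumption 2: the carbinol carbon made in step 7 and the sulfone-bearing carbon made in step 13 are expected as mixtures and are left undefined in the SMILES, since both are removed as stereocentres in steps 14 and 15.

## Route

Step 1
Reactants: 1 butane-2,3-dione; 2 dimethyl 3-oxopentanedioate (2 equiv)
Product: 5 tetramethyl cis-3,7-dihydroxy-1,5-dimethylbicyclo[3.3.0]octa-2,6-diene-2,4,6,8-tetracarboxylate, via hydroxycyclopentenone 1:1 adduct 3 (not isolated), via cyclopentenone 2:1 adduct 4 (not isolated)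
Conditions: NaHCO3, H2O (pH about 8.3), rt, 24 h; product collected by filtration
Reagents that add atoms: none
Why: Weiss–Cook condensation: the doubly activated CH2 of 2 adds to one carbonyl of 1 (aldol), the other CH2 closes onto the neighbouring carbonyl and water is lost to give hydroxycyclopentenone 3; a second molecule of 2 adds in Michael fashion to the methyl-bearing β-carbon, β-elimination of the remaining hydroxyl gives enone 4, and an intramolecular Michael addition closes the second ring. The closest known reaction type is this very condensation of 1,2-diketones with 3-oxoglutarates in aqueous hydrogen carbonate buffer, from which the 2:1 adduct separates as its bis-enol. The first ring closes by a 5-exo-trig aldol addition (enolexo, through the ester enolate) and the second by a 5-exo-trig Michael addition. Both quaternary stereocentres are the former carbonyl carbons of 1, and their cis relation is enforced by the ring fusion, because the tethered carbanion of 4 can only reach the face of the enone on which it is held and a trans-fused bicyclo[3.3.0]octane is prohibitively strained; the ester-bearing carbons are of no consequence since they become CH2 in step 2. The step needs 2:1 stoichiometry and attack at the carbonyl carbons of 1 rather than reaction at its methyl groups, which is secured by the much higher acidity of the β-keto ester CH2 groups at pH about 8 and by precipitation of 5, which pulls the reversible aldol and Michael equilibria to the product. Each unit of 2 thereby delivers a three-carbon bridge between the two methyl-bearing carbons, one bridge being the CH2–CH2–CH2 of the final cyclopentane and the other the carbon atoms at the roots of the two side chains.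

Step 2
Reactants: 5 tetramethyl cis-3,7-dihydroxy-1,5-dimethylbicyclo[3.3.0]octa-2,6-diene-2,4,6,8-tetracarboxylate
Product: 7 cis-1,5-dimethylbicyclo[3.3.0]octane-3,7-dione, via bicyclic tetra-acid 6 (not isolated)
Conditions: 1 M HCl, AcOH, reflux
Reagents that add atoms: none
Why: Acid hydrolysis and fourfold decarboxylation of the β-keto ester groups removes the activating groups of the key step and leaves the quaternary centres untouched.

Step 3
Reactants: 7 cis-1,5-dimethylbicyclo[3.3.0]octane-3,7-dione
Product: 8 cis-1,5-dimethylbicyclo[3.3.0]octane-3,7-dione mono(2,2-dimethylpropane-1,3-diyl) ketal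
Conditions: 2,2-dimethylpropane-1,3-diol (1.0 equiv), p-TsOH·H2O (cat.), benzene, reflux, Dean–Stark; recovered 7 and bis-ketal (hydrolysed back to 7) recycled
Reagents that add atoms: 2,2-dimethylpropane-1,3-diol, OCC(C)(C)CO
Why: Ketalization of one of two homotopic carbonyl groups (they are exchanged by the C2 axis of 7) can give only one mono-ketal, so the statistical mixture is separable and the rest is recycled.

Step 4
Reactants: 8 cis-1,5-dimethylbicyclo[3.3.0]octane-3,7-dione mono(2,2-dimethylpropane-1,3-diyl) ketal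
Product: 11 cis-1,5-dimethylbicyclo[3.3.0]octan-3-one (meso), via hydrazone 9 (not isolated), via deoxygenated ketal 10 (not isolated)
Conditions: N2H4·H2O, KOH, diethylene glycol, 130 °C then 200 °C; then 2 M HCl, THF, rt
Reagents that add atoms: water, O
Why: Wolff–Kishner reduction (Huang–Minlon modification) turns the free carbonyl into the third ring CH2 while the base-stable ketal survives, and the acidic work-up should release the remaining ketone; no stereocentre is touched.

Step 5
Reactants: 11 cis-1,5-dimethylbicyclo[3.3.0]octan-3-one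
Product: 13 (1S,5R)-1,5-dimethyl-3-(trimethylsilyloxy)bicyclo[3.3.0]oct-2-ene, via lithium enolate 12 (not isolated)
Conditions: C2-symmetric bis(1-phenylethyl)amine (enantiomer chosen for the 1S,5R configuration of 13), n-BuLi, LiCl, Me3SiCl (in situ quench), THF, −78 °C; Et3N, pentane, non-aqueous work-up
Reagents that add atoms: chlorotrimethylsilane, C[Si](C)(C)Cl
Why: Enantiotopos-selective deprotonation with a C2-symmetric chiral lithium amide and internal silyl quench, a reaction type established for prochiral cyclohexanones and cis-bicyclo[3.3.0]octan-3-ones, removes a proton from one of the two mirror-related CH2 groups, and this choice fixes the absolute configuration of both quaternary carbons at once because their relative configuration is already locked.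

Step 6
Reactants: 13 (1S,5R)-1,5-dimethyl-3-(trimethylsilyloxy)bicyclo[3.3.0]oct-2-ene
Product: 15 2-[(1R,2R)-2-formyl-1,2-dimethylcyclopentyl]acetic acid, via trimethylsilyl ester 14 (not isolated)
Conditions: O3, CH2Cl2, −78 °C; Me2S, −78 °C to rt; aqueous work-up
Reagents that add atoms: ozone, [O-][O+]=O
Why: Ozonolysis of the silyl enol ether, the only C=C bond present, should give the aldehyde from the CH terminus and the acid from the oxygen-bearing terminus, so ring B opens into the two differentiated side-chain roots; the aldehyde has no α-hydrogen and cannot epimerize.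

Step 7
Reactants: 15 2-[(1R,2R)-2-formyl-1,2-dimethylcyclopentyl]acetic acid; 16 1-chloro-3-methylbut-2-ene (2.4 equiv)
Product: 19 (4aR,7aR)-4a,7a-dimethyl-1-(3-methylbut-2-en-1-yl)hexahydrocyclopenta[c]pyran-3(1H)-one, via prenylbarium chloride 17 (not isolated), via hydroxy acid 18 (not isolated)
Conditions: BaI2, lithium biphenylide, THF, rt (activated barium); 16, −78 °C; 15, −78 °C; 1 M HCl work-up; PPTS (cat.), CH2Cl2, rt
Reagents that add atoms: none
Why: Allylic barium reagents add to aldehydes through their CH2 (α) terminus without allylic transposition at −78 °C, the first equivalent only deprotonating the acid, and the resulting δ-hydroxy acid should lactonize under mild acid helped by the gem-dialkyl effect; the new carbinol centre is formed without control and is oxidized away in step 14.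

Step 8
Reactants: 20 4-methoxy-2-methylphenol
Product: 21 2-bromo-4-methoxy-6-methylphenol
Conditions: Br2 (1.0 equiv), CH2Cl2, 0 °C
Reagents that add atoms: bromine, BrBr
Why: Electrophilic aromatic bromination is directed by the free hydroxyl to its only open ortho position, the para position being blocked by the methoxy group.

Step 9
Reactants: 21 2-bromo-4-methoxy-6-methylphenol
Product: 22 1-bromo-2,5-dimethoxy-3-methylbenzene
Conditions: MeI, K2CO3, acetone, reflux
Reagents that add atoms: iodomethane, CI
Why: Williamson O-methylation of the phenoxide masks the future quinone as a 1,4-dimethoxyarene that tolerates the organometallic steps.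

Step 10
Reactants: 22 1-bromo-2,5-dimethoxy-3-methylbenzene; 23 1-bromo-3-methylbut-2-ene
Product: 25 2,5-dimethoxy-1-methyl-3-(3-methylbut-2-en-1-yl)benzene, via aryllithium 24 (not isolated)
Conditions: n-BuLi, THF, −78 °C; CuBr·SMe2 (0.1 equiv), 23, −78 °C to 0 °C
Reagents that add atoms: none
Why: Bromine–lithium exchange followed by copper-catalysed SN2 allylation places the prenyl group at the former C–Br position, the ortho-substituted aryl nucleophile attacking the unhindered CH2 terminus of 23.

Step 11
Reactants: 25 2,5-dimethoxy-1-methyl-3-(3-methylbut-2-en-1-yl)benzene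
Product: 26 (2E)-4-(2,5-dimethoxy-3-methylphenyl)-2-methylbut-2-en-1-ol
Conditions: SeO2 (0.5 equiv), t-BuOOH, salicylic acid (cat.), CH2Cl2, rt
Reagents that add atoms: selenium dioxide, O=[Se]=O; tert-butyl hydroperoxide, CC(C)(C)OO
Why: Selenium dioxide allylic oxidation (ene reaction then [2,3]-sigmatropic shift) hydroxylates the (E)-methyl group at the more substituted alkene terminus, which sets the E trisubstituted alkene of the target.

Step 12
Reactants: 26 (2E)-4-(2,5-dimethoxy-3-methylphenyl)-2-methylbut-2-en-1-ol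
Product: 28 1-[(2E)-4-(benzenesulfonyl)-3-methylbut-2-en-1-yl]-2,5-dimethoxy-3-methylbenzene, via allylic bromide 27 (not isolated)
Conditions: PBr3, Et2O, 0 °C; crude bromide, PhSO2Na, DMF, rt
Reagents that add atoms: sodium benzenesulfinate, [Na+].[O-]S(=O)c1ccccc1
Why: Bromination of the primary allylic alcohol and SN2 S-alkylation of benzenesulfinate at the primary carbon should give the thermodynamically preferred primary allylic sulfone with the E geometry kept.

Step 13
Reactants: 19 (4aR,7aR)-4a,7a-dimethyl-1-(3-methylbut-2-en-1-yl)hexahydrocyclopenta[c]pyran-3(1H)-one; 28 1-[(2E)-4-(benzenesulfonyl)-3-methylbut-2-en-1-yl]-2,5-dimethoxy-3-methylbenzene (2.2 equiv)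
Product: 30 (4E)-3-(benzenesulfonyl)-6-(2,5-dimethoxy-3-methylphenyl)-1-[(1R,2R)-2-(1-hydroxy-4-methylpent-3-en-1-yl)-1,2-dimethylcyclopentyl]-4-methylhex-4-en-2-one, via lithiated sulfone 29 (not isolated)
Conditions: 28, n-BuLi (2.1 equiv), THF, −78 °C; 19, −78 °C to −20 °C; aq. NH4Cl; excess 28 recovered
Reagents that add atoms: none
Why: Claisen-type acylation of an α-sulfonyl carbanion by a lactone occurs at the carbon next to sulfur, so the alkene stays E and out of conjugation, and the second equivalent of carbanion deprotonates the β-keto sulfone as it forms and so prevents over-addition; the sulfone-bearing centre is a mixture and is removed in step 15.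

Step 14
Reactants: 30 (4E)-3-(benzenesulfonyl)-6-(2,5-dimethoxy-3-methylphenyl)-1-[(1R,2R)-2-(1-hydroxy-4-methylpent-3-en-1-yl)-1,2-dimethylcyclopentyl]-4-methylhex-4-en-2-one
Product: 31 (4E)-3-(benzenesulfonyl)-6-(2,5-dimethoxy-3-methylphenyl)-1-[(1R,2R)-1,2-dimethyl-2-(4-methylpent-3-enoyl)cyclopentyl]-4-methylhex-4-en-2-one
Conditions: Dess–Martin periodinane (1.5 equiv), NaHCO3, CH2Cl2, 0 °C to rt
Reagents that add atoms: none
Why: Dess–Martin oxidation converts hindered homoallylic alcohols into β,γ-unsaturated ketones under buffered, non-basic conditions, so the prenyl double bond should not move into conjugation, and any cyclic hemiketal form of 30 drains through its open form.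

Step 15
Reactants: 31 (4E)-3-(benzenesulfonyl)-6-(2,5-dimethoxy-3-methylphenyl)-1-[(1R,2R)-1,2-dimethyl-2-(4-methylpent-3-enoyl)cyclopentyl]-4-methylhex-4-en-2-one
Product: 33 (4E)-6-(2,5-dimethoxy-3-methylphenyl)-1-[(1R,2R)-1,2-dimethyl-2-(4-methylpent-3-enoyl)cyclopentyl]-4-methylhex-4-en-2-one, via samarium dienolate 32 (not isolated)
Conditions: SmI2 (2.5 equiv), THF/MeOH (10:1), −78 °C
Reagents that add atoms: none
Why: Reductive desulfonylation of a β-keto sulfone by SmI2 is fast at −78 °C, where the unactivated hindered ketone is left alone, and the dienolate is protonated by methanol at its α-carbon, which should keep the alkene E and β,γ to the carbonyl.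

Step 16
Reactants: 33 (4E)-6-(2,5-dimethoxy-3-methylphenyl)-1-[(1R,2R)-1,2-dimethyl-2-(4-methylpent-3-enoyl)cyclopentyl]-4-methylhex-4-en-2-one
Product: 34 2-[(2E)-6-[(1R,2R)-1,2-dimethyl-2-(4-methylpent-3-enoyl)cyclopentyl]-3-methyl-5-oxohex-2-en-1-yl]-6-methylcyclohexa-2,5-diene-1,4-dione
Conditions: (NH4)2Ce(NO3)6 (2.5 equiv), MeCN/H2O (2:1), 0 °C, 15 min
Reagents that add atoms: water, O
Why: Oxidative demethylation of a 1,4-dimethoxyarene to the 1,4-benzoquinone by ceric ammonium nitrate is fast at 0 °C, so the trisubstituted alkenes and the two β,γ-unsaturated ketones should survive the brief exposure.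

## Compound list

1 | butane-2,3-dione | CC(=O)C(C)=O | starting material
2 | dimethyl 3-oxopentanedioate | COC(=O)CC(=O)CC(=O)OC | starting material
3 | dimethyl 5-hydroxy-4,5-dimethyl-2-oxocyclopent-3-ene-1,3-dicarboxylate (configuration not assigned) | COC(=O)C1=C(C)C(C)(O)C(C(=O)OC)C1=O | intermediate
4 | dimethyl 3-(1,5-dimethoxy-1,3,5-trioxopentan-2-yl)-2,3-dimethyl-5-oxocyclopent-1-ene-1,4-dicarboxylate (configuration not assigned) | COC(=O)CC(=O)C(C(=O)OC)C1(C)C(C)=C(C(=O)OC)C(=O)C1C(=O)OC | intermediate
5 | tetramethyl cis-3,7-dihydroxy-1,5-dimethylbicyclo[3.3.0]octa-2,6-diene-2,4,6,8-tetracarboxylate | C[C@]12C(C(=O)OC)=C(O)C(C(=O)OC)[C@@]1(C)C(C(=O)OC)=C(O)C2C(=O)OC | intermediate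
6 | cis-1,5-dimethyl-3,7-dioxobicyclo[3.3.0]octane-2,4,6,8-tetracarboxylic acid | C[C@]12C(C(=O)O)C(=O)C(C(=O)O)[C@@]1(C)C(C(=O)O)C(=O)C2C(=O)O | intermediate
7 | cis-1,5-dimethylbicyclo[3.3.0]octane-3,7-dione | O=C1C[C@]2(C)CC(=O)C[C@]2(C)C1 | intermediate
8 | cis-1,5-dimethylbicyclo[3.3.0]octane-3,7-dione mono(2,2-dimethylpropane-1,3-diyl) ketal | O=C1C[C@]2(C)CC3(OCC(C)(C)CO3)C[C@]2(C)C1 | intermediate
9 | hydrazone of 8 | NN=C1C[C@]2(C)CC3(OCC(C)(C)CO3)C[C@]2(C)C1 | intermediate
10 | cis-1,5-dimethylbicyclo[3.3.0]octan-3-one 2,2-dimethylpropane-1,3-diyl ketal | C1C[C@]2(C)CC3(OCC(C)(C)CO3)C[C@]2(C)C1 | intermediate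
11 | cis-(1R,5S)-1,5-dimethylbicyclo[3.3.0]octan-3-one (meso) | O=C1C[C@]2(C)CCC[C@]2(C)C1 | intermediate
12 | lithium (1S,5R)-1,5-dimethylbicyclo[3.3.0]oct-2-en-3-olate | [Li]OC1=C[C@]2(C)CCC[C@]2(C)C1 | intermediate
13 | (1S,5R)-1,5-dimethyl-3-(trimethylsilyloxy)bicyclo[3.3.0]oct-2-ene | C[Si](C)(C)OC1=C[C@]2(C)CCC[C@]2(C)C1 | intermediate
14 | trimethylsilyl 2-[(1R,2R)-2-formyl-1,2-dimethylcyclopentyl]acetate | O=C[C@]1(C)CCC[C@]1(C)CC(=O)O[Si](C)(C)C | intermediate
15 | 2-[(1R,2R)-2-formyl-1,2-dimethylcyclopentyl]acetic acid | O=C[C@]1(C)CCC[C@]1(C)CC(=O)O | intermediate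
16 | 1-chloro-3-methylbut-2-ene | CC(C)=CCCl | starting material
17 | (3-methylbut-2-en-1-yl)barium chloride | CC(C)=CC[Ba]Cl | intermediate
18 | 2-[(1R,2R)-2-(1-hydroxy-4-methylpent-3-en-1-yl)-1,2-dimethylcyclopentyl]acetic acid (carbinol epimers) | CC(C)=CCC(O)[C@]1(C)CCC[C@]1(C)CC(=O)O | intermediate
19 | (4aR,7aR)-4a,7a-dimethyl-1-(3-methylbut-2-en-1-yl)hexahydrocyclopenta[c]pyran-3(1H)-one (epimers at C1) | CC(C)=CCC1[C@]2(C)CCC[C@]2(C)CC(=O)O1 | intermediate
20 | 4-methoxy-2-methylphenol | COc1ccc(O)c(C)c1 | starting material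
21 | 2-bromo-4-methoxy-6-methylphenol | COc1cc(C)c(O)c(Br)c1 | intermediate
22 | 1-bromo-2,5-dimethoxy-3-methylbenzene | COc1cc(C)c(OC)c(Br)c1 | intermediate
23 | 1-bromo-3-methylbut-2-ene | CC(C)=CCBr | starting material
24 | (2,5-dimethoxy-3-methylphenyl)lithium | [Li]c1cc(OC)cc(C)c1OC | intermediate
25 | 2,5-dimethoxy-1-methyl-3-(3-methylbut-2-en-1-yl)benzene | COc1cc(C)c(OC)c(CC=C(C)C)c1 | intermediate
26 | (2E)-4-(2,5-dimethoxy-3-methylphenyl)-2-methylbut-2-en-1-ol | COc1cc(C)c(OC)c(C/C=C(\C)CO)c1 | intermediate
27 | 1-[(2E)-4-bromo-3-methylbut-2-en-1-yl]-2,5-dimethoxy-3-methylbenzene | COc1cc(C)c(OC)c(C/C=C(\C)CBr)c1 | intermediate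
28 | 1-[(2E)-4-(benzenesulfonyl)-3-methylbut-2-en-1-yl]-2,5-dimethoxy-3-methylbenzene | COc1cc(C)c(OC)c(C/C=C(\C)CS(=O)(=O)c2ccccc2)c1 | intermediate
29 | [(2E)-1-(benzenesulfonyl)-4-(2,5-dimethoxy-3-methylphenyl)-2-methylbut-2-en-1-yl]lithium | [Li]C(S(=O)(=O)c1ccccc1)/C(C)=C/Cc1cc(OC)cc(C)c1OC | intermediate
30 | (4E)-3-(benzenesulfonyl)-6-(2,5-dimethoxy-3-methylphenyl)-1-[(1R,2R)-2-(1-hydroxy-4-methylpent-3-en-1-yl)-1,2-dimethylcyclopentyl]-4-methylhex-4-en-2-one (mixture at the carbinol and sulfone-bearing carbons) | CC(C)=CCC(O)[C@]1(C)CCC[C@]1(C)CC(=O)C(S(=O)(=O)c2ccccc2)/C(C)=C/Cc3cc(OC)cc(C)c3OC | intermediate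
31 | (4E)-3-(benzenesulfonyl)-6-(2,5-dimethoxy-3-methylphenyl)-1-[(1R,2R)-1,2-dimethyl-2-(4-methylpent-3-enoyl)cyclopentyl]-4-methylhex-4-en-2-one (mixture at the sulfone-bearing carbon) | CC(C)=CCC(=O)[C@]1(C)CCC[C@]1(C)CC(=O)C(S(=O)(=O)c2ccccc2)/C(C)=C/Cc3cc(OC)cc(C)c3OC | intermediate
32 | diiodosamarium dienolate of 33 (trivalent samarium) | CC(C)=CCC(=O)[C@]1(C)CCC[C@]1(C)CC(O[Sm](I)I)=C/C(C)=C/Cc2cc(OC)cc(C)c2OC | intermediate
33 | (4E)-6-(2,5-dimethoxy-3-methylphenyl)-1-[(1R,2R)-1,2-dimethyl-2-(4-methylpent-3-enoyl)cyclopentyl]-4-methylhex-4-en-2-one | CC(C)=CCC(=O)[C@]1(C)CCC[C@]1(C)CC(=O)C/C(C)=C/Cc2cc(OC)cc(C)c2OC | intermediate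
34 | 2-[(2E)-6-[(1R,2R)-1,2-dimethyl-2-(4-methylpent-3-enoyl)cyclopentyl]-3-methyl-5-oxohex-2-en-1-yl]-6-methylcyclohexa-2,5-diene-1,4-dione | CC(C)=CCC(=O)[C@]1(C)CCC[C@]1(C)CC(=O)C/C(C)=C/CC1=CC(=O)C=C(C)C1=O | target

## Step count and risks

Total step count: 16. Longest linear sequence: 11 steps (steps 1 to 7 and 13 to 16, from butane-2,3-dione); the sulfone branch is steps 8 to 12.

Steps most likely to fail:

Step 5. The chiral amide may discriminate poorly between the two enantiotopic CH2 groups next to the bridgehead methyl groups, giving material of low enantiomeric purity. The fallback is a resolution; it sets out from 11 and comes back at 15. LDA and chlorotrimethylsilane (THF, −78 °C) would give the lithium enolate as a racemate, 12 together with its mirror image lithium (1R,5S)-1,5-dimethylbicyclo[3.3.0]oct-2-en-3-olate F1, and from it the silyl enol ether as a racemate, 13 together with (1R,5S)-1,5-dimethyl-3-(trimethylsilyloxy)bicyclo[3.3.0]oct-2-ene F2. Ozonolysis as in step 6 would pass through 14 and its mirror image trimethylsilyl 2-[(1S,2S)-2-formyl-1,2-dimethylcyclopentyl]acetate F3 to the racemic acid, 15 together with 2-[(1S,2S)-2-formyl-1,2-dimethylcyclopentyl]acetic acid F4. Fractional crystallization of the salt with a tertiary amine that cannot form an imine, N,N-dimethyl-1-phenylethylammonium 2-[(1R,2R)-2-formyl-1,2-dimethylcyclopentyl]acetate F5 (from the amine enantiomer whose salt with 15 is the less soluble one), and acidification would return 15.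

Step 7. Allylic transposition of the barium reagent (attack through the dimethyl-substituted terminus) or incomplete formation of active barium may erode the yield of the linear prenyl carbinol at this very hindered aldehyde. The fallback builds the same carbinol from an epoxide and a vinyl nucleophile, with no allylic ambiguity; it sets out from 15 and comes back at 19. Esterification with (trimethylsilyl)diazomethane (MeOH/toluene) would give methyl 2-[(1R,2R)-2-formyl-1,2-dimethylcyclopentyl]acetate F6. Corey–Chaykovsky methylenation (trimethylsulfonium iodide, n-BuLi, THF, −10 °C) would give methyl 2-[(1R,2R)-1,2-dimethyl-2-(oxiran-2-yl)cyclopentyl]acetate F7. Opening at the CH2 terminus with (2-methylprop-1-en-1-yl)magnesium bromide and CuI (cat.) in THF at −30 °C would give the magnesium alkoxide of methyl 2-[(1R,2R)-2-(1-hydroxy-4-methylpent-3-en-1-yl)-1,2-dimethylcyclopentyl]acetate F8, which should close to 19 on warming with loss of methoxide.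

Step 13. Acylation at the neopentyl-type lactone carbonyl may be slow, and proton transfer from the lactone CH2 to the carbanion may compete, leaving starting materials. The fallback replaces acylation and desulfonylation by carbonyl addition and oxidation; it sets out from 19 (and from alcohol 26) and comes back at 33, bypassing 30 to 32. DIBAL-H (CH2Cl2, −78 °C) would reduce 19 to the lactol (4aR,7aR)-4a,7a-dimethyl-1-(3-methylbut-2-en-1-yl)octahydrocyclopenta[c]pyran-3-ol F9. Alcohol 26 would be converted (MsCl, LiCl, 2,4,6-collidine, DMF, 0 °C) into 1-[(2E)-4-chloro-3-methylbut-2-en-1-yl]-2,5-dimethoxy-3-methylbenzene F10 and this, with activated barium as in step 7, into [(2E)-4-(2,5-dimethoxy-3-methylphenyl)-2-methylbut-2-en-1-yl]barium chloride F11. Addition of F11 (2.2 equiv, the first deprotonating the lactol) to the open hydroxy aldehyde form of F9 at −78 °C, through its CH2 terminus and with the E geometry kept, would give (4E)-6-(2,5-dimethoxy-3-methylphenyl)-1-[(1R,2R)-2-(1-hydroxy-4-methylpent-3-en-1-yl)-1,2-dimethylcyclopentyl]-4-methylhex-4-en-2-ol F12. Dess–Martin oxidation of both carbinols (NaHCO3, CH2Cl2) would give 33.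

Further compounds
F1 | step 5 | lithium (1R,5S)-1,5-dimethylbicyclo[3.3.0]oct-2-en-3-olate | [Li]OC1=C[C@@]2(C)CCC[C@@]2(C)C1
F2 | step 5 | (1R,5S)-1,5-dimethyl-3-(trimethylsilyloxy)bicyclo[3.3.0]oct-2-ene | C[Si](C)(C)OC1=C[C@@]2(C)CCC[C@@]2(C)C1
F3 | step 5 | trimethylsilyl 2-[(1S,2S)-2-formyl-1,2-dimethylcyclopentyl]acetate | O=C[C@@]1(C)CCC[C@@]1(C)CC(=O)O[Si](C)(C)C
F4 | step 5 | 2-[(1S,2S)-2-formyl-1,2-dimethylcyclopentyl]acetic acid | O=C[C@@]1(C)CCC[C@@]1(C)CC(=O)O
F5 | step 5 | N,N-dimethyl-1-phenylethylammonium 2-[(1R,2R)-2-formyl-1,2-dimethylcyclopentyl]acetate (one enantiomer of the amine, whose configuration the SMILES omits) | O=C[C@]1(C)CCC[C@]1(C)CC(=O)[O-].CC([NH+](C)C)c1ccccc1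
F6 | step 7 | methyl 2-[(1R,2R)-2-formyl-1,2-dimethylcyclopentyl]acetate | O=C[C@]1(C)CCC[C@]1(C)CC(=O)OC
F7 | step 7 | methyl 2-[(1R,2R)-1,2-dimethyl-2-(oxiran-2-yl)cyclopentyl]acetate | C1OC1[C@]2(C)CCC[C@]2(C)CC(=O)OC
F8 | step 7 | methyl 2-[(1R,2R)-2-(1-hydroxy-4-methylpent-3-en-1-yl)-1,2-dimethylcyclopentyl]acetate | CC(C)=CCC(O)[C@]1(C)CCC[C@]1(C)CC(=O)OC
F9 | step 13 | (4aR,7aR)-4a,7a-dimethyl-1-(3-methylbut-2-en-1-yl)octahydrocyclopenta[c]pyran-3-ol | CC(C)=CCC1[C@]2(C)CCC[C@]2(C)CC(O)O1
F10 | step 13 | 1-[(2E)-4-chloro-3-methylbut-2-en-1-yl]-2,5-dimethoxy-3-methylbenzene | COc1cc(C)c(OC)c(C/C=C(\C)CCl)c1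
F11 | step 13 | [(2E)-4-(2,5-dimethoxy-3-methylphenyl)-2-methylbut-2-en-1-yl]barium chloride | COc1cc(C)c(OC)c(C/C=C(\C)C[Ba]Cl)c1
F12 | step 13 | (4E)-6-(2,5-dimethoxy-3-methylphenyl)-1-[(1R,2R)-2-(1-hydroxy-4-methylpent-3-en-1-yl)-1,2-dimethylcyclopentyl]-4-methylhex-4-en-2-ol | CC(C)=CCC(O)[C@]1(C)CCC[C@]1(C)CC(O)C/C(C)=C/Cc2cc(OC)cc(C)c2OC
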